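Ring B is disconnected at C4a–C4 and C8a–C1, so that both carbon substituents of the isocoumarin come from one malonate inserted across a 3-aryloxy-5-methoxybenzyne. The key step exploits the three contiguous carbons of ring B, C8 (aryl ether oxygen), C8a (carrying carbonyl carbon C1) and C4a (carrying C4): the C8 oxygen steers the malonate carbon to C4a and the ester to C8a, giving the homophthalate in one operation. Its precursor is the fully protected ring A diaryl ether whose ring B bears Me3Si at C8a, flanked by the ether oxygen and a triflate at C4a. Hexanoylation, decarboxylation and enol lactonisation then close the pyranone.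

Key step: step 11

Remarks on the chemistry (assumptions):
- Ring A is the benzoic acid ring (C1 carboxyl, C2 and C4 oxygens, C5 ether oxygen, C6 side chain). Ring B atoms are numbered as in 1H-isochromen-1-one (C1, O2, C3, C4, C4a, C5 to C8, C8a), also in the open-chain intermediates.
- Orsellinic acid, N-methoxy-N-methylhexanamide, 4-methoxyaniline, diallyl malonate and hexanoyl chloride are taken as purchased; the Weinreb amide is otherwise one step from hexanoyl chloride and MeNHOMe·HCl.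
- The malonate is used as its diallyl ester. Zerovalent palladium later removes both allyl groups under neutral conditions, so the ring B acid is free and the ring A acid still a benzyl ester when the lactone is closed.
- The target has no stereocentre. The one stereocentre that appears on the way (product of step 12) is racemic and is lost in step 13.

Step 1
Reactants: 1 orsellinic acid (2,4-dihydroxy-6-methylbenzoic acid)
Product: 2 benzyl 2,4-bis(benzyloxy)-6-methylbenzoate
Conditions: BnBr (3.5 equiv), K2CO3, DMF, rt then 60 °C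
Reagents that add atoms: benzyl bromide, BrCc1ccccc1
Why: Carboxylate and phenoxide O-alkylation (Williamson type); the carboxylate is esterified first at rt, which blocks decarboxylation before the chelated 2-OH is benzylated on warming.

Step 2
Reactants: 2 benzyl 2,4-bis(benzyloxy)-6-methylbenzoate
Product: 3 benzyl 4,6-bis(benzyloxy)-3-bromo-2-methylbenzoate
Conditions: NBS (1.05 equiv), MeCN, 0 °C to rt, dark
Reagents that add atoms: N-bromosuccinimide, O=C1CCC(=O)N1Br
Why: Electrophilic aromatic bromination at ring A C5, which is para to the 2-benzyloxy group, ortho to the 4-benzyloxy group and less crowded than C3 between two ethers; this is the usual halogenation site of 2,4-dialkoxy-6-alkylbenzoates.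

Step 3
Reactants: 3 benzyl 4,6-bis(benzyloxy)-3-bromo-2-methylbenzoate; 4 N-methoxy-N-methylhexanamide
Product: 5 benzyl 4,6-bis(benzyloxy)-3-bromo-2-(2-oxoheptyl)benzoate
Conditions: LiN(iPr)2 (1.3 equiv), THF, −78 °C; then 4, −78 to −40 °C; aq. NH4Cl
Reagents that add atoms: none
Why: Lateral (benzylic) lithiation of the ortho-toluate and acylation by the Weinreb amide, whose stable tetrahedral adduct prevents over-addition; the amide base does not exchange the aryl bromide and the doubly ortho-substituted benzyl ester resists self-condensation.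

Step 4
Reactants: 5 benzyl 4,6-bis(benzyloxy)-3-bromo-2-(2-oxoheptyl)benzoate
Product: 6 benzyl 4,6-bis(benzyloxy)-3-bromo-2-[(2-pentyl-1,3-dioxolan-2-yl)methyl]benzoate
Conditions: (Me3SiOCH2)2 (1.5 equiv), Me3SiOTf (5 mol %), CH2Cl2, −78 to −20 °C; pyridine quench
Reagents that add atoms: 1,2-bis(trimethylsilyloxy)ethane, C[Si](C)(C)OCCO[Si](C)(C)C
Why: Ketalisation with the bis-silyl ether of ethylene glycol under silyl triflate catalysis, driven by loss of hexamethyldisiloxane and cold enough that the ketone does not enol-lactonise onto the benzyl ester.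

Step 5
Reactants: 6 benzyl 4,6-bis(benzyloxy)-3-bromo-2-[(2-pentyl-1,3-dioxolan-2-yl)methyl]benzoate
Product: 8 benzyl 4,6-bis(benzyloxy)-3-hydroxy-2-[(2-pentyl-1,3-dioxolan-2-yl)methyl]benzoate, via pinacol boronate 7 (not isolated)
Conditions: PdCl2(MeCN)2 (2 mol %), SPhos (8 mol %), pinacolborane, Et3N, 1,4-dioxane, 80 °C; then 30 % H2O2, aq. NaOH, THF, 0 °C
Reagents that add atoms: pinacolborane, CC1(C)OBOC1(C)C (boron group of 7); hydrogen peroxide, OO (phenol oxygen of 8)
Why: Palladium-catalysed Miyaura-type borylation of the aryl bromide (the bulky biarylphosphine tolerates the two ortho substituents) followed by oxidation of the C–B bond gives the ring A phenol at the position of the bromine.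

Step 6
Reactants: 9 4-methoxyaniline
Product: 10 2,6-diiodo-4-methoxyaniline
Conditions: BnMe3N+ ICl2− (2.1 equiv), CaCO3, CH2Cl2/MeOH, rt
Reagents that add atoms: benzyltrimethylammonium dichloroiodate, C[N+](C)(C)Cc1ccccc1.Cl[I-]Cl
Why: Electrophilic aromatic iodination directed by the free amino group, whose two ortho positions are open while its para position is blocked by methoxy.

Step 7
Reactants: 10 2,6-diiodo-4-methoxyaniline
Product: 12 2-bromo-1,3-diiodo-5-methoxybenzene, via diazonium bromide 11 (not isolated)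
Conditions: t-BuONO (1.5 equiv), CuBr2 (1.2 equiv), MeCN, 0 to 60 °C
Reagents that add atoms: tert-butyl nitrite, CC(C)(C)ON=O (second nitrogen of 11); CuBr2, [Cu+2].[Br-].[Br-] (bromine of 12)
Why: Sandmeyer bromination with non-aqueous diazotisation, which suits the weakly basic 2,6-diiodoaniline; the diazonium group is replaced by bromide through copper-mediated electron transfer.

Step 8
Reactants: 8 benzyl 4,6-bis(benzyloxy)-3-hydroxy-2-[(2-pentyl-1,3-dioxolan-2-yl)methyl]benzoate; 12 2-bromo-1,3-diiodo-5-methoxybenzene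
Product: 13 benzyl 4,6-bis(benzyloxy)-3-(2-bromo-3-iodo-5-methoxyphenoxy)-2-[(2-pentyl-1,3-dioxolan-2-yl)methyl]benzoate
Conditions: CuI (10 mol %), picolinic acid (20 mol %), K3PO4, DMSO, 90 °C; 12 in excess (3 equiv)
Reagents that add atoms: none
Why: Ullmann-type C–O coupling with a copper/picolinate catalyst, a system suited to joining 2,6-disubstituted phenols with ortho-substituted aryl iodides; iodide reacts far faster than bromide and the excess of the symmetrical diiodide limits double arylation.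

Step 9
Reactants: 13 benzyl 4,6-bis(benzyloxy)-3-(2-bromo-3-iodo-5-methoxyphenoxy)-2-[(2-pentyl-1,3-dioxolan-2-yl)methyl]benzoate
Product: 15 benzyl 4,6-bis(benzyloxy)-3-(2-bromo-3-hydroxy-5-methoxyphenoxy)-2-[(2-pentyl-1,3-dioxolan-2-yl)methyl]benzoate, via pinacol boronate 14 (not isolated)
Conditions: PdCl2(dppf) (3 mol %), pinacolborane, Et3N, 1,4-dioxane, 70 °C; then 30 % H2O2, aq. NaOH, THF, 0 °C
Reagents that add atoms: pinacolborane, CC1(C)OBOC1(C)C (boron group of 14); hydrogen peroxide, OO (phenol oxygen of 15)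
Why: Chemoselective Miyaura-type borylation of the C–I bond (oxidative addition to iodide precedes that to the neighbouring bromide) and oxidation of the boronate give the phenol at C4a next to the bromine at C8a.

Step 10
Reactants: 15 benzyl 4,6-bis(benzyloxy)-3-(2-bromo-3-hydroxy-5-methoxyphenoxy)-2-[(2-pentyl-1,3-dioxolan-2-yl)methyl]benzoate
Product: 18 benzyl 4,6-bis(benzyloxy)-3-[5-methoxy-3-(trifluoromethylsulfonyloxy)-2-(trimethylsilyl)phenoxy]-2-[(2-pentyl-1,3-dioxolan-2-yl)methyl]benzoate, via trimethylsilyl ether 16 (not isolated), via lithium phenoxide 17 (not isolated)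
Conditions: (Me3Si)2NH, THF, 65 °C, then evaporation; n-BuLi (1.05 equiv), THF, −100 to −78 °C; Tf2O, −78 °C
Reagents that add atoms: hexamethyldisilazane, C[Si](C)(C)N[Si](C)(C)C (Me3Si group); triflic anhydride, O=S(=O)(OS(=O)(=O)C(F)(F)F)C(F)(F)F (CF3SO2 group)
Why: O-silylation, bromine–lithium exchange and 1,3 O-to-C silyl migration (retro-Brook rearrangement) place Me3Si on C8a between the two oxygens, and the released phenoxide is triflated in the same flask; at −100 °C halogen–metal exchange outruns addition to the hindered benzyl ester.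

Step 11
Reactants: 18 benzyl 4,6-bis(benzyloxy)-3-[5-methoxy-3-(trifluoromethylsulfonyloxy)-2-(trimethylsilyl)phenoxy]-2-[(2-pentyl-1,3-dioxolan-2-yl)methyl]benzoate; 19 diallyl malonate
Product: 21 benzyl 3-{2-[(allyloxy)carbonyl]-3-[2-(allyloxy)-2-oxoethyl]-5-methoxyphenoxy}-4,6-bis(benzyloxy)-2-[(2-pentyl-1,3-dioxolan-2-yl)methyl]benzoate, via aryne 20 (not isolated)
Conditions: CsF (3 equiv), 19 (3 equiv), MeCN, 60 °C
Reagents that add atoms: none
Why: Fluoride removes Me3Si from C8a and triflate leaves from C4a to give aryne 20; the malonate enolate adds through carbon to C4a, the aryl anion formed at C8a attacks one ester carbonyl, and the strained four-membered alkoxide fragments, so the aryne is inserted into a C–C σ bond of the malonate (new bonds C4a–C4 and C8a–C1). The closest known reaction type is the fluoride-induced acyl-alkylation of arynes from 2-(trimethylsilyl)aryl triflates with malonates and β-keto esters, which gives homophthalates. No ring of the product is closed; the only ring formed is the transient four-membered alkoxide, closed 4-exo-trig and reopened at once. No stereocentre is created. The step needs regioselective addition, secured by the inductively withdrawing aryloxy group at C8, which distorts the aryne so that the nucleophile attacks the remote carbon C4a and negative charge develops at C8a next to oxygen; the 6-methoxy group is meta to C4a and does not oppose this. The excess of 19 suppresses a second arylation at the acidic CH2 of 21.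

Step 12
Reactants: 21 benzyl 3-{2-[(allyloxy)carbonyl]-3-[2-(allyloxy)-2-oxoethyl]-5-methoxyphenoxy}-4,6-bis(benzyloxy)-2-[(2-pentyl-1,3-dioxolan-2-yl)methyl]benzoate; 22 hexanoyl chloride
Product: 23 benzyl 3-{2-[(allyloxy)carbonyl]-3-[1-(allyloxy)-1,3-dioxooctan-2-yl]-5-methoxyphenoxy}-4,6-bis(benzyloxy)-2-[(2-pentyl-1,3-dioxolan-2-yl)methyl]benzoate (racemic)
Conditions: LiN(SiMe3)2 (2.2 equiv), THF, −78 °C; 22 (1.1 equiv), −78 °C; AcOH quench at −78 °C
Reagents that add atoms: none
Why: Crossed Claisen-type C-acylation of the lithium enolate of the arylacetic ester by the acid chloride, with the second equivalent of base taking up the more acidic β-keto ester; the cold quench forestalls rearrangement of the allyl ester enolate and lactonisation onto the ring B ester, and the new stereocentre forms as a racemate that is lost in step 13.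

Step 13
Reactants: 23 benzyl 3-{2-[(allyloxy)carbonyl]-3-[1-(allyloxy)-1,3-dioxooctan-2-yl]-5-methoxyphenoxy}-4,6-bis(benzyloxy)-2-[(2-pentyl-1,3-dioxolan-2-yl)methyl]benzoate (racemic)
Product: 25 benzyl 4,6-bis(benzyloxy)-3-[2-carboxy-5-methoxy-3-(2-oxoheptyl)phenoxy]-2-[(2-pentyl-1,3-dioxolan-2-yl)methyl]benzoate, via keto diacid 24 (not isolated)
Conditions: Pd(PPh3)4 (5 mol %), morpholine (6 equiv), THF, rt to 40 °C; cold dilute citric acid work-up
Reagents that add atoms: none
Why: Tsuji–Trost deallylation, in which zerovalent palladium ionises both allyl esters and morpholine takes up the allyl groups, followed by loss of CO2 from β-keto acid 24; benzyl ester, benzyl ethers and dioxolane are untouched.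

Step 14
Reactants: 25 benzyl 4,6-bis(benzyloxy)-3-[2-carboxy-5-methoxy-3-(2-oxoheptyl)phenoxy]-2-[(2-pentyl-1,3-dioxolan-2-yl)methyl]benzoate
Product: 27 benzyl 4,6-bis(benzyloxy)-3-[(6-methoxy-1-oxo-3-pentyl-1H-isochromen-8-yl)oxy]-2-(2-oxoheptyl)benzoate, via isocoumarin ketal 26 (not isolated)
Conditions: Ac2O, NaOAc, 80 °C; evaporation; 2 M aq. HCl/THF (1:4), rt
Reagents that add atoms: water, O
Why: Enol lactonisation through the mixed anhydride (6-exo-trig attack of the enol oxygen on the activated ring B carboxyl) closes the isocoumarin while ring A is inert as benzyl ester and ketal; mild aqueous acid then hydrolyses the dioxolane without cyclising the ring A keto ester.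

Step 15
Reactants: 27 benzyl 4,6-bis(benzyloxy)-3-[(6-methoxy-1-oxo-3-pentyl-1H-isochromen-8-yl)oxy]-2-(2-oxoheptyl)benzoate
Product: 28 β-collatolic acid, 2,4-dihydroxy-5-[(6-methoxy-1-oxo-3-pentyl-1H-isochromen-8-yl)oxy]-6-(2-oxoheptyl)benzoic acid
Conditions: H2 (1 atm), Pd/C (10 wt %), EtOAc, rt, stopped at complete debenzylation
Reagents that add atoms: none
Why: Hydrogenolysis of the two benzyl ethers and the benzyl ester under neutral conditions at rt, which the decarboxylation-prone dihydroxybenzoic acid tolerates; O-benzyl cleavage should be faster than reduction of the trisubstituted C3=C4 bond of the enol lactone.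

Compound list
1 | orsellinic acid (2,4-dihydroxy-6-methylbenzoic acid) | Cc1cc(O)cc(O)c1C(=O)O | starting material
2 | benzyl 2,4-bis(benzyloxy)-6-methylbenzoate | Cc1cc(OCc2ccccc2)cc(OCc2ccccc2)c1C(=O)OCc1ccccc1 | intermediate
3 | benzyl 4,6-bis(benzyloxy)-3-bromo-2-methylbenzoate | Cc1c(Br)c(OCc2ccccc2)cc(OCc2ccccc2)c1C(=O)OCc1ccccc1 | intermediate
4 | N-methoxy-N-methylhexanamide | CCCCCC(=O)N(C)OC | starting material
5 | benzyl 4,6-bis(benzyloxy)-3-bromo-2-(2-oxoheptyl)benzoate | CCCCCC(=O)Cc1c(Br)c(OCc2ccccc2)cc(OCc2ccccc2)c1C(=O)OCc1ccccc1 | intermediate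
6 | benzyl 4,6-bis(benzyloxy)-3-bromo-2-[(2-pentyl-1,3-dioxolan-2-yl)methyl]benzoate | CCCCCC1(Cc2c(Br)c(OCc3ccccc3)cc(OCc3ccccc3)c2C(=O)OCc2ccccc2)OCCO1 | intermediate
7 | benzyl 4,6-bis(benzyloxy)-2-[(2-pentyl-1,3-dioxolan-2-yl)methyl]-3-(4,4,5,5-tetramethyl-1,3,2-dioxaborolan-2-yl)benzoate | CCCCCC1(Cc2c(B3OC(C)(C)C(C)(C)O3)c(OCc3ccccc3)cc(OCc3ccccc3)c2C(=O)OCc2ccccc2)OCCO1 | intermediate
8 | benzyl 4,6-bis(benzyloxy)-3-hydroxy-2-[(2-pentyl-1,3-dioxolan-2-yl)methyl]benzoate | CCCCCC1(Cc2c(O)c(OCc3ccccc3)cc(OCc3ccccc3)c2C(=O)OCc2ccccc2)OCCO1 | intermediate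
9 | 4-methoxyaniline | COc1ccc(N)cc1 | starting material
10 | 2,6-diiodo-4-methoxyaniline | COc1cc(I)c(N)c(I)c1 | intermediate
11 | 2,6-diiodo-4-methoxybenzenediazonium bromide | COc1cc(I)c([N+]#N)c(I)c1.[Br-] | intermediate
12 | 2-bromo-1,3-diiodo-5-methoxybenzene | COc1cc(I)c(Br)c(I)c1 | intermediate
13 | benzyl 4,6-bis(benzyloxy)-3-(2-bromo-3-iodo-5-methoxyphenoxy)-2-[(2-pentyl-1,3-dioxolan-2-yl)methyl]benzoate | CCCCCC1(Cc2c(Oc3cc(OC)cc(I)c3Br)c(OCc3ccccc3)cc(OCc3ccccc3)c2C(=O)OCc2ccccc2)OCCO1 | intermediate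
14 | benzyl 4,6-bis(benzyloxy)-3-[2-bromo-5-methoxy-3-(4,4,5,5-tetramethyl-1,3,2-dioxaborolan-2-yl)phenoxy]-2-[(2-pentyl-1,3-dioxolan-2-yl)methyl]benzoate | CCCCCC1(Cc2c(Oc3cc(OC)cc(B4OC(C)(C)C(C)(C)O4)c3Br)c(OCc3ccccc3)cc(OCc3ccccc3)c2C(=O)OCc2ccccc2)OCCO1 | intermediate
15 | benzyl 4,6-bis(benzyloxy)-3-(2-bromo-3-hydroxy-5-methoxyphenoxy)-2-[(2-pentyl-1,3-dioxolan-2-yl)methyl]benzoate | CCCCCC1(Cc2c(Oc3cc(OC)cc(O)c3Br)c(OCc3ccccc3)cc(OCc3ccccc3)c2C(=O)OCc2ccccc2)OCCO1 | intermediate
16 | benzyl 4,6-bis(benzyloxy)-3-[2-bromo-5-methoxy-3-(trimethylsilyloxy)phenoxy]-2-[(2-pentyl-1,3-dioxolan-2-yl)methyl]benzoate | CCCCCC1(Cc2c(Oc3cc(OC)cc(O[Si](C)(C)C)c3Br)c(OCc3ccccc3)cc(OCc3ccccc3)c2C(=O)OCc2ccccc2)OCCO1 | intermediate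
17 | lithium 3-{4,6-bis(benzyloxy)-3-[(benzyloxy)carbonyl]-2-[(2-pentyl-1,3-dioxolan-2-yl)methyl]phenoxy}-5-methoxy-2-(trimethylsilyl)phenolate | CCCCCC1(Cc2c(Oc3cc(OC)cc([O-])c3[Si](C)(C)C)c(OCc3ccccc3)cc(OCc3ccccc3)c2C(=O)OCc2ccccc2)OCCO1.[Li+] | intermediate
18 | benzyl 4,6-bis(benzyloxy)-3-[5-methoxy-3-(trifluoromethylsulfonyloxy)-2-(trimethylsilyl)phenoxy]-2-[(2-pentyl-1,3-dioxolan-2-yl)methyl]benzoate (aryne precursor) | CCCCCC1(Cc2c(Oc3cc(OC)cc(OS(=O)(=O)C(F)(F)F)c3[Si](C)(C)C)c(OCc3ccccc3)cc(OCc3ccccc3)c2C(=O)OCc2ccccc2)OCCO1 | intermediate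
19 | diallyl malonate | C=CCOC(=O)CC(=O)OCC=C | starting material
20 | benzyl 4,6-bis(benzyloxy)-3-(2,3-didehydro-5-methoxyphenoxy)-2-[(2-pentyl-1,3-dioxolan-2-yl)methyl]benzoate (aryne, triple bond between C4a and C8a) | CCCCCC1(Cc2c(OC3=CC(OC)=CC#C3)c(OCc3ccccc3)cc(OCc3ccccc3)c2C(=O)OCc2ccccc2)OCCO1 | intermediate
21 | benzyl 3-{2-[(allyloxy)carbonyl]-3-[2-(allyloxy)-2-oxoethyl]-5-methoxyphenoxy}-4,6-bis(benzyloxy)-2-[(2-pentyl-1,3-dioxolan-2-yl)methyl]benzoate (diallyl homophthalate of ring B) | CCCCCC1(Cc2c(Oc3cc(OC)cc(CC(=O)OCC=C)c3C(=O)OCC=C)c(OCc3ccccc3)cc(OCc3ccccc3)c2C(=O)OCc2ccccc2)OCCO1 | intermediate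
22 | hexanoyl chloride | CCCCCC(Cl)=O | starting material
23 | benzyl 3-{2-[(allyloxy)carbonyl]-3-[1-(allyloxy)-1,3-dioxooctan-2-yl]-5-methoxyphenoxy}-4,6-bis(benzyloxy)-2-[(2-pentyl-1,3-dioxolan-2-yl)methyl]benzoate (racemic) | CCCCCC1(Cc2c(Oc3cc(OC)cc(C(C(=O)CCCCC)C(=O)OCC=C)c3C(=O)OCC=C)c(OCc3ccccc3)cc(OCc3ccccc3)c2C(=O)OCc2ccccc2)OCCO1 | intermediate
24 | benzyl 4,6-bis(benzyloxy)-3-[2-carboxy-3-(1-carboxy-2-oxoheptyl)-5-methoxyphenoxy]-2-[(2-pentyl-1,3-dioxolan-2-yl)methyl]benzoate (racemic) | CCCCCC1(Cc2c(Oc3cc(OC)cc(C(C(=O)CCCCC)C(=O)O)c3C(=O)O)c(OCc3ccccc3)cc(OCc3ccccc3)c2C(=O)OCc2ccccc2)OCCO1 | intermediate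
25 | benzyl 4,6-bis(benzyloxy)-3-[2-carboxy-5-methoxy-3-(2-oxoheptyl)phenoxy]-2-[(2-pentyl-1,3-dioxolan-2-yl)methyl]benzoate | CCCCCC1(Cc2c(Oc3cc(OC)cc(CC(=O)CCCCC)c3C(=O)O)c(OCc3ccccc3)cc(OCc3ccccc3)c2C(=O)OCc2ccccc2)OCCO1 | intermediate
26 | benzyl 4,6-bis(benzyloxy)-3-[(6-methoxy-1-oxo-3-pentyl-1H-isochromen-8-yl)oxy]-2-[(2-pentyl-1,3-dioxolan-2-yl)methyl]benzoate | CCCCCC1(Cc2c(Oc3cc(OC)cc4cc(CCCCC)oc(=O)c34)c(OCc3ccccc3)cc(OCc3ccccc3)c2C(=O)OCc2ccccc2)OCCO1 | intermediate
27 | benzyl 4,6-bis(benzyloxy)-3-[(6-methoxy-1-oxo-3-pentyl-1H-isochromen-8-yl)oxy]-2-(2-oxoheptyl)benzoate | CCCCCC(=O)Cc1c(Oc2cc(OC)cc3cc(CCCCC)oc(=O)c23)c(OCc2ccccc2)cc(OCc2ccccc2)c1C(=O)OCc1ccccc1 | intermediate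
28 | β-collatolic acid, 2,4-dihydroxy-5-[(6-methoxy-1-oxo-3-pentyl-1H-isochromen-8-yl)oxy]-6-(2-oxoheptyl)benzoic acid | CCCCCC(=O)Cc1c(Oc2cc(OC)cc3cc(CCCCC)oc(=O)c23)c(O)cc(O)c1C(=O)O | target

Total step count: 15
Longest linear sequence: 13 steps (steps 1 to 5 and 8 to 15); steps 6 and 7 form the short second branch.

Steps most likely to fail

Step 8 (hindered Ullmann coupling). The phenol is flanked by two ortho substituents and the iodide by bromine, so C–O bond formation may be too slow and lose out to hydrodeiodination or to a second arylation of the diiodide. Fallback: replace copper catalysis by metal-free arylation with a diaryliodonium salt. It sets out from 12 and 8. Oxidation of one C–I bond of 12 with 3-chloroperbenzoic acid and TsOH·H2O in MeCN, followed by ligand exchange with 1,3,5-trimethoxybenzene, gives (2-bromo-3-iodo-5-methoxyphenyl)(2,4,6-trimethoxyphenyl)iodonium tosylate F1, a trivalent iodine reagent whose trimethoxyphenyl group is not transferred. Phenol 8, KOt-Bu and F1 in THF at rt then give diaryl ether 13, where the route is rejoined.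

Step 11 (aryne insertion). After addition of the malonate, the aryl anion at C8a may be protonated before it reaches the ester carbonyl (plain arylation without acyl transfer). The acidic CH2 of the product may also add to a second aryne, or the neighbouring benzyloxy oxygen of ring A may capture the aryne. Fallback: build the isocoumarin without an aryne, by SNAr, Sonogashira coupling and cycloisomerisation. It sets out from 8. SNAr on purchased 2-bromo-6-fluoro-4-methoxybenzaldehyde (Cs2CO3, DMF, 80 °C; the fluoride ortho to the formyl group is displaced) gives benzyl 4,6-bis(benzyloxy)-3-(3-bromo-2-formyl-5-methoxyphenoxy)-2-[(2-pentyl-1,3-dioxolan-2-yl)methyl]benzoate F2. Sonogashira coupling with hept-1-yne (PdCl2(PPh3)2, CuI, Et3N) gives the alkynyl aldehyde F3. Pinnick oxidation (NaClO2, NaH2PO4, 2-methylbut-2-ene) gives the 2-alkynylbenzoic acid F4. Acid-promoted 6-endo-dig cycloisomerisation (catalytic TfOH or AuCl3, CH2Cl2) gives isocoumarin 26, where the route is rejoined (hydrolysis part of step 14, then step 15).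

Step 12 (C-acylation of the homophthalate). The enolate may be acylated on oxygen or twice, the allyl ester enolate may undergo sigmatropic rearrangement on warming, and the product enolate may lactonise onto the ring B ester before the C4 carboxyl has been removed. Fallback: acylate the cyclic anhydride instead of the open-chain enolate. It sets out from 21. Pd(PPh3)4 and morpholine remove both allyl groups to give the homophthalic acid F5. Ac2O at rt closes the homophthalic anhydride F6. Hexanoyl chloride 22 with Et3N in MeCN at 0 °C acylates its acidic C4 to give the 4-hexanoyl anhydride F7. Warming with aqueous NaHCO3 in THF opens the anhydride to keto diacid 24, which loses CO2 to give keto acid 25, where the route is rejoined.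

Further compounds
F1 | step 8 | (2-bromo-3-iodo-5-methoxyphenyl)(2,4,6-trimethoxyphenyl)iodonium tosylate | COc1cc(I)c(Br)c([I+]c2c(OC)cc(OC)cc2OC)c1.Cc1ccc(S(=O)(=O)[O-])cc1
F2 | step 11 | benzyl 4,6-bis(benzyloxy)-3-(3-bromo-2-formyl-5-methoxyphenoxy)-2-[(2-pentyl-1,3-dioxolan-2-yl)methyl]benzoate | CCCCCC1(Cc2c(Oc3cc(OC)cc(Br)c3C=O)c(OCc3ccccc3)cc(OCc3ccccc3)c2C(=O)OCc2ccccc2)OCCO1
F3 | step 11 | benzyl 4,6-bis(benzyloxy)-3-[2-formyl-3-(hept-1-yn-1-yl)-5-methoxyphenoxy]-2-[(2-pentyl-1,3-dioxolan-2-yl)methyl]benzoate | CCCCCC1(Cc2c(Oc3cc(OC)cc(C#CCCCCC)c3C=O)c(OCc3ccccc3)cc(OCc3ccccc3)c2C(=O)OCc2ccccc2)OCCO1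
F4 | step 11 | benzyl 4,6-bis(benzyloxy)-3-[2-carboxy-3-(hept-1-yn-1-yl)-5-methoxyphenoxy]-2-[(2-pentyl-1,3-dioxolan-2-yl)methyl]benzoate | CCCCCC1(Cc2c(Oc3cc(OC)cc(C#CCCCCC)c3C(=O)O)c(OCc3ccccc3)cc(OCc3ccccc3)c2C(=O)OCc2ccccc2)OCCO1
F5 | step 12 | benzyl 4,6-bis(benzyloxy)-3-[2-carboxy-3-(carboxymethyl)-5-methoxyphenoxy]-2-[(2-pentyl-1,3-dioxolan-2-yl)methyl]benzoate | CCCCCC1(Cc2c(Oc3cc(OC)cc(CC(=O)O)c3C(=O)O)c(OCc3ccccc3)cc(OCc3ccccc3)c2C(=O)OCc2ccccc2)OCCO1
F6 | step 12 | benzyl 4,6-bis(benzyloxy)-3-[(6-methoxy-1,3-dioxo-3,4-dihydro-1H-isochromen-8-yl)oxy]-2-[(2-pentyl-1,3-dioxolan-2-yl)methyl]benzoate | CCCCCC1(Cc2c(Oc3cc(OC)cc4CC(=O)OC(=O)c34)c(OCc3ccccc3)cc(OCc3ccccc3)c2C(=O)OCc2ccccc2)OCCO1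
F7 | step 12 | benzyl 4,6-bis(benzyloxy)-3-[(4-hexanoyl-6-methoxy-1,3-dioxo-3,4-dihydro-1H-isochromen-8-yl)oxy]-2-[(2-pentyl-1,3-dioxolan-2-yl)methyl]benzoate (racemic) | CCCCCC1(Cc2c(Oc3cc(OC)cc4C(C(=O)CCCCC)C(=O)OC(=O)c34)c(OCc3ccccc3)cc(OCc3ccccc3)c2C(=O)OCc2ccccc2)OCCO1
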